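Making first product cannot have emptied the north-east flask of its coupling partner: at 20.0 h the 63.1 % of first product had taken, one for one, 25.2 % of the charge.

all flasks: temperature 90 °C
- north-east: substrate 1 M; coupling partner 2.5 equiv; the very flask that is asked about, followed so far
- flask: substrate 1.0 M; coupling partner 2.50 equiv; time 25 h

north-east run (percent of the substrate charged)

| time / h | first product / % | substrate / % |
|---|---|---|
| 3.00 | 38.2 | 61.0 |
| 6.00 | 50.0 | 49.5 |
| 8.00 | 52.8 | 44.9 |
| 12.0 | 58.0 | 39.2 |
| 15.0 | 60.7 | 37.0 |
| 20.0 | 63.1 | 34.4 |

(readings scatter by 0.3 percentage points)

- green: change nothing and wait 25 h more
- violet: at 25 h raise the temperature by 15 K, then wait 25 h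
- red: at 25 h take out 90 % of the first product then present, then wait 25 h

- removed first product is counted in
- the earlier runs do not show what temperature does; that part of a forecast is a guess

- first product, in percent of the substrate first charged, at 25 h
- the option that brings most further first product ("none" if no option brings more than 2 percentage points) (green / violet / red / none)
- first product present, with what was taken out counted in, in percent of the substrate first charged, after green
- first product present, with what was taken out counted in, in percent of the substrate first charged, after red

Yet the chance per hour that a free substrate molecule reacted, a pseudo-first-order rate constant read from the fall of ln c(substrate), dropped from 0.165 /h over the first 3.00 h to 0.0146 /h between 15.0 h and 20.0 h. That is a factor of 11.3, while first product grew by a factor of 1.65 from 3.00 h to 20.0 h. So I doubted that first product held the reaction back, and I took the chance as a gauge of c(coupling partner), which meant that partner was going elsewhere.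

Each partner molecule therefore stood at a fork, and I reckoned its odds: the partner share, the part of the spent coupling partner that ended as first product, came to 27.7 %, a selectivity. At that share the whole charge pays for 69.2 %. Holding the chance at 0.0146 /h gave me 65.5 % at 25 h, so green promised 3.7 percentage points, above the margin. My reckoning held the share fixed when first product was taken out, so I set red equal to green, as an estimate. Violet might move the share, in a direction the earlier runs do not show, and I chose it. On a repeat, c(coupling partner) is the reading to add.

The forecast gave 64.8 % (64.2 % to 65.5 %), 66.8 % after green and 83 % after red, and chose red, where I differed, with the words “Removing product pulls the equilibrium forward”.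

The north-east flask gave 64.6 % at 25.0 h, and violet brought most, 7.6 points against 4.2 points for green and 4.9 points for red. Coupling partner then stood at 2.96 % of its charge. With that amount the partner share comes to 26.6 %, beside my 27.7 %, and green ended at 68.8 %, beside my 69.2 %. Red ended at 69.5 %, 0.70 points above green, so the two were not equal as I had set them.

    substrate + coupling partner → first product (k = 0.120 /M/h, Ea = 93.0 kJ/mol)
    coupling partner + first product ⇌ double product (K = 0.610 /M, k = 0.0110 /M/h, Ea = 88.0 kJ/mol, ΔH = −10.0 kJ/mol)
    coupling partner → decomposed reagent (k = 0.0110 /h, Ea = 115 kJ/mol)
    2 coupling partner → self-condensation product (k = 0.0980 /M/h, Ea = 100 kJ/mol)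
    (constants at 90 °C)

With 0.620 equiv of coupling partner, my share pays for 17.2 %. That flask held 34.8 % at 25.0 h with 4.0 % of its partner left, a share of 58.5 %, twice mine, so the share belongs to the charge.

(The data are simulated from invented constants, noise included.)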